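## Structural features

The target is an achiral diaryl ether of two pentasubstituted benzene rings, in which one oxygen joins C3 of ring A to C2' of ring B; there is no other ring and no stereocentre, so no stereocentres stand next to each other and only constitution has to be controlled. Ring A carries CH2OH at C1, Br at C2, the ether oxygen at C3, OH at C4, Br at C5 and H at C6, and ring B carries CH2OH at C1', the ether oxygen at C2', a catechol at C3'/C4', Br at C5' and H at C6'. The ether oxygen is flanked on both rings by two ortho substituents (C2–Br and C4–OH; C1'–CH2OH and C3'–OH), so the real difficulty is a tetra-ortho-substituted ether between electron-rich rings, together with the correct placement of the six ring A substituents. The fragile groups are the two para-hydroxybenzyl alcohols (they ionise to quinone methides in acid, strong base or heat and then condense to diarylmethanes), the ring B catechol (air-sensitive in base) and the three aryl bromides (no hydrogenolysis, aryl–metal chemistry or palladium catalysis late in the route). The key step uses the fact that C1 is para to the C4 hydroxyl and C1' is para to the C4' hydroxyl, while all four positions ortho to these hydroxyls (C3, C5, C3', C5') are already substituted. Without C1, ring A is a mirror-symmetric 1,4-dibromo-2,3-dioxygenated benzene, and without C1' and the C5' bromine ring B is a symmetric 2-oxygenated resorcinol.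

## Logic of the disconnections

First, the C3' hydroxyl of 10 is traced back to a methyl ether; only the O–CH3 bond at C3' changes, and the path runs through 9 to 8. A free C3' phenoxide would activate C6', its para position, in the step that builds the benzylic carbons. The methyl group is already present in 1, so it costs no step to install. The skeleton is not simplified, but the two phenols that must react in the key step become the only ionisable oxygens. The demand on the forward step is that a boron Lewis acid also turns the two benzylic alcohols into the bromides of 9, so the same operation must end with a buffered hydrolysis.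

Second, the C1–CH2OH and C1'–CH2OH bonds of 8 are cut together, giving 6 and two molecules of 7. Each of these carbons is para to a phenol whose two ortho positions are filled, so the phenoxide can react nowhere else. The gain is large: the two bromines of ring A are no longer different, the two oxygens of ring A need no differentiation, and neither ring needs a carbon substituent beforehand. The forward step must be a two-fold para-hydroxymethylation that consumes one molecule of 7 per ring and stops at the benzyl alcohol.

Third, the C4–O bond of ring A in 6 is cut; the hydroxyl goes back through 5 to the C–F bond of 4. A phenol cannot sit on ring A while the diaryl ether is made there, because its anion would stop substitution, whereas fluorine activates the neighbouring carbon and later serves as leaving group. A para-methoxybenzyl ether is preferred to a benzyl ether because it leaves in CF3CO2H. Hydrogenolysis would endanger three C–Br bonds, and a chloroborane would attack the methyl ether wedged between two oxygens. The forward step must replace a fluoride that has an aryloxy neighbour, in a substrate that is a phenoxide under the conditions, without loss of bromine.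

Fourth, the diaryl ether bond C3–O of 4 is cut on the ring A side, giving 2 and 3. Because 3 is symmetric, either fluorine gives the same product, and the fluorine that remains is the future C4 oxygen. Both fragments are then simple: 3 is commercial and 2 is one step from a commercial diol. The forward step requires 2 to react once, through the hydroxyl flanked by OMe and H and not through the one next to bromine.

Fifth, the C5'–Br bond of 2 is cut, giving 1. C4 and C6 of 1 are equivalent and C5 is meta to both hydroxyls, so only one mono-bromide can form. The only demand is to stop after one bromination.

## Other disconnections considered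

Alternative 1: The cut is the C3–O ether bond, made together with the C4–O acyl bond, with C1' carried as a ketone and then as a lactone carbonyl.
- Forward key step: benzophenone A2 (ring A with the acyl group at C3 and OH at C4, ring B with OH at C2') would be oxidised at the ring A phenol with PhI(OAc)2. The C2' hydroxyl would add to C3 to give the racemic spiro dienone A3, and a shift of the acyl group from C3 to the C4 oxygen would rearomatise ring A and give depsidone A1.
- In favour: the ortho relation of ether oxygen and C4 oxygen on ring A is fixed by the mechanism. C1' is in the skeleton from the start, so no late C–C bond is made next to the hindered ether.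
- Better than the chosen plan on the end-game: one hydride reduction of A1 should open the lactone to C1'–CH2OH and C4–OH, cleave the carbonate and remove the pivalate, with no Lewis acid and no benzylic bromide.
- Equal on stereochemistry: neither plan has any to control, since the spiro centre of A3 is lost again.
- Against, structure: A2 is a hexasubstituted benzophenone with three bromines and differentiated oxygens. The symmetry of ring A is not used, the two bromines of ring A must be placed separately, and the ketone must be formed between two crowded rings without aryl–metal chemistry that the C–Br bonds would not survive.
- Against, mechanism: the phenol to be oxidised carries an ortho acyl group and two bromines and is electron-poor, and the attacking ring B phenol is deactivated by the carbonate and the ketone. Capture of the oxidised ring at C1 by acetate and migration of a group other than acyl from A3 are open competing paths.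
- Step economy: well over ten steps are expected, against six.

Alternative 2: The cut removes three bonds of ring A (C1–C2, C3–C4, C5–C6), so that ring A is assembled from three alkynes.
- Forward key step: diyne A5, in which an aryl ynol ether carrying ring B and a propargyl ether are joined through a diisopropylsilyl tether, would cyclotrimerise with alkyne A6 under [Rh(cod)2]BF4 and BINAP. The product is benzoxasilole A4, in which ring A and a fused five-membered oxasilole are closed.
- In favour and better than the chosen plan: the positions of C1 (CH2O), C2 (silicon as a bromine placeholder) and C3 (aryloxy) follow from connectivity and not from aromatic substitution. The diaryl ether oxygen comes in with a ring B phenol, so no substitution at a weakly activated fluoride is needed.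
- Against: the orientation of A6 (ethoxy at C4 next to the aryloxy group, silyl at C5) rests only on the electronic and steric bias of the insertion. Both ynol ethers and the Si–O tether are sensitive to hydrolysis.
- Against, after the key step: A4 still needs two ipso-bromodesilylations (the oxasilole C2–Si bond and the C5–SiMe3 bond) in the presence of an electron-rich ring B, cleavage of one ethyl and two methyl ethers, and an ester reduction.
- Comparison: ring A is available here from a symmetric commercial arene, so the de novo construction buys no simplification. The ether cleavage would meet the same benzylic bromide detour as the chosen end-game (equal). The route would be at least twice as long.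

Alternative 3: The cut removes C1'–C2' and C5'–C6' of ring B.
- Forward key step: diene A8 (1-aryloxy, 2-methoxy, 3-silyloxy) and methyl propiolate A9 would combine on heating. Loss of the two-carbon saturated bridge in the same operation would give benzoate A7.
- In favour: C1' arrives as an ester in the right place, and the contiguous oxygens at C2', C3' and C4' are set by the diene.
- Better than the chosen plan on one point: the later bromination at C5' would be unambiguous, because after desilylation it is the only position ortho to the C4' hydroxyl and the para position is blocked. The chosen step 2 has to rely on site selection between two hydroxyls.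
- Against, structure: the ring A half of A8 is an unsymmetrical pentasubstituted aryl ether (ester, two different bromines, methoxy). Making it is the real problem and the cycloaddition does not solve it.
- Against, mechanism: the enol ether oxygen of A8 must be attached to a hindered, electron-poor phenol. The donors on the diene do not all direct the same way (the C3' methoxy opposes the C2' aryloxy and C4' silyloxy groups). The cycloreversion needs high temperature with a labile silyl dienol ether.
- Against, after the key step: A7 needs desilylation, bromination, reduction of two esters beside aryl bromides and cleavage of two methyl ethers. The last of these ends in the same benzylic bromide hydrolysis as the chosen route (equal, not better).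
- Step economy: clearly longer than six steps.

Key step: step 5

Assumption: rotation about the two C–O bonds of the diaryl ether is taken to be fast at room temperature, so the target is treated as achiral and no stereochemical element is planned.

## Route

Step 1
Reactants: 1 2-methoxybenzene-1,3-diol (2-methoxyresorcinol)
Product: 2 4-bromo-2-methoxybenzene-1,3-diol
Conditions: NBS (0.95 equiv, slow addition), THF, –78 °C → –20 °C
Reagents that add atoms: N-bromosuccinimide, O=C1CCC(=O)N1Br
Why: Electrophilic aromatic bromination; C4 and C6 of the symmetric diol are equivalent (each ortho to one OH and para to the other) and C5 is meta to both, so only one mono-bromide can form, and a slight deficit of NBS at low temperature should limit the 4,6-dibromide.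

Step 2
Reactants: 2 4-bromo-2-methoxybenzene-1,3-diol (1.2 equiv); 3 1,4-dibromo-2,3-difluorobenzene
Product: 4 6-bromo-3-(3,6-dibromo-2-fluorophenoxy)-2-methoxyphenol
Conditions: Cs2CO3 (3 equiv), degassed DMSO, 100 °C, Ar
Reagents that add atoms: none
Why: Nucleophilic aromatic substitution (addition–elimination) at a C–F carbon of 3 that is activated inductively by the ortho fluorine and the ortho and meta bromines. The phenoxide flanked by OMe and H is more basic and much less hindered than the one between OMe and Br, which would have to attack a carbon itself flanked by F and Br, so the ether should form at the former. The two fluorines of 3 are equivalent, and the new aryloxy group makes the second fluoride too unreactive for a phenoxide, so substitution should stop after one.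

Step 3
Reactants: 4 6-bromo-3-(3,6-dibromo-2-fluorophenoxy)-2-methoxyphenol
Product: 5 6-bromo-3-{3,6-dibromo-2-[(4-methoxyphenyl)methoxy]phenoxy}-2-methoxyphenol
Conditions: 4-MeOC6H4CH2OH (4 equiv), KOtBu (3.5 equiv), NMP, 90 °C, Ar
Reagents that add atoms: 4-methoxybenzyl alcohol, COc1ccc(CO)cc1
Why: Nucleophilic aromatic substitution of the remaining fluoride by a primary alkoxide, with fluoride a far better leaving group than bromide in addition–elimination. Keeping the alcohol in excess over KOtBu leaves the base as the less basic benzylic alkoxide, which should limit aryne formation. The ring B phenol is present as its phenoxide, which also makes ring B a poor leaving group and protects the diaryl ether from alkoxide attack.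

Step 4
Reactants: 5 6-bromo-3-{3,6-dibromo-2-[(4-methoxyphenyl)methoxy]phenoxy}-2-methoxyphenol
Product: 6 3,6-dibromo-2-(4-bromo-3-hydroxy-2-methoxyphenoxy)phenol
Conditions: CF3CO2H, C6HMe5 (3 equiv), CH2Cl2, 0 °C → rt
Reagents that add atoms: none
Why: Acidolysis of the para-methoxybenzyl aryl ether through the stabilised 4-methoxybenzyl cation, which pentamethylbenzene traps by Friedel–Crafts alkylation before it can alkylate C1' of ring B. The methyl ether, the diaryl ether and the C–Br bonds are inert to CF3CO2H.

Step 5
Reactants: 6 3,6-dibromo-2-(4-bromo-3-hydroxy-2-methoxyphenoxy)phenol; 7 formaldehyde (37% aqueous solution; two molecules are incorporated, one per ring)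
Product: 8 3,6-dibromo-2-[4-bromo-3-hydroxy-6-(hydroxymethyl)-2-methoxyphenoxy]-4-(hydroxymethyl)phenol
Conditions: 37% aq. HCHO (20 equiv), NaOH (3 equiv), H2O–THF, 0 °C → rt, N2; then AcOH to pH 6, 0 °C
Reagents that add atoms: formaldehyde, C=O (the second molecule of 7, which supplies the carbon and oxygen of the second CH2OH group)
Why: NaOH converts both phenols of 6 into phenoxides, each of which reacts as a vinylogous enolate through the carbon para to its oxygen (C1 on ring A, C1' on ring B) with one molecule of formaldehyde; the 4-(hydroxymethyl)cyclohexa-2,5-dienone formed tautomerises back to the aromatic phenoxide, so two C–C bonds form in one operation and two molecules of 7 end up in 8. The closest known reaction type is the Lederer–Manasse hydroxymethylation of phenols, in the form used for 2,6-disubstituted phenols, which can only give para-hydroxybenzyl alcohols. No ring is closed and no stereocentre is created. Site selectivity is needed on both rings and comes from the substrate: C3, C5, C3' and C5' already carry oxygen or bromine, and the remaining hydrogens at C6 and C6' are meta to the phenoxide oxygens and receive no charge. The C3' oxygen stays a methyl ether, so no phenoxide stands para to C6'. The second requirement is to stop at the benzyl alcohol: a large excess of formaldehyde, dilution and a temperature at or below ambient should keep addition to formaldehyde faster than attack of a still unsubstituted para carbon on a quinone methide derived from product, which would give diarylmethanes. Ring A, whose phenoxide is stabilised by two bromines, is expected to react more slowly than ring B, so the reaction is followed until the mono-adduct has gone and is then neutralised cold with AcOH to avoid acid ionisation of the new benzylic alcohols.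

Step 6
Reactants: 8 3,6-dibromo-2-[4-bromo-3-hydroxy-6-(hydroxymethyl)-2-methoxyphenoxy]-4-(hydroxymethyl)phenol
Product: 10 6-bromo-3-[2,5-dibromo-6-hydroxy-3-(hydroxymethyl)phenoxy]-4-(hydroxymethyl)benzene-1,2-diol (target CNP0104332.0), via bis(bromomethyl)triphenol 9 (not isolated)
Conditions: BBr3 (8 equiv), CH2Cl2, –78 °C → 0 °C; H2O, 0 °C; then acetone–H2O, NaHCO3, rt
Reagents that add atoms: boron tribromide, BrB(Br)Br (supplies the benzylic bromine of 9); water, O (supplies the benzylic oxygens of 10)
Why: Lewis-acid cleavage of the aryl methyl ether by BBr3, which also converts both benzylic alcohols into bromides to give 9 after the aqueous quench. These para-hydroxybenzyl bromides should then solvolyse readily in buffered aqueous acetone to return both CH2OH groups. The diaryl ether and the aryl bromides are inert to BBr3.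

## Compound list

1 | 2-methoxybenzene-1,3-diol (2-methoxyresorcinol) | COc1c(O)cccc1O | starting material
2 | 4-bromo-2-methoxybenzene-1,3-diol | COc1c(O)ccc(Br)c1O | intermediate
3 | 1,4-dibromo-2,3-difluorobenzene | Fc1c(Br)ccc(Br)c1F | starting material
4 | 6-bromo-3-(3,6-dibromo-2-fluorophenoxy)-2-methoxyphenol | COc1c(O)c(Br)ccc1Oc1c(F)c(Br)ccc1Br | intermediate
5 | 6-bromo-3-{3,6-dibromo-2-[(4-methoxyphenyl)methoxy]phenoxy}-2-methoxyphenol | COc1ccc(COc2c(Br)ccc(Br)c2Oc2ccc(Br)c(O)c2OC)cc1 | intermediate
6 | 3,6-dibromo-2-(4-bromo-3-hydroxy-2-methoxyphenoxy)phenol | Oc1c(Br)ccc(Br)c1Oc1ccc(Br)c(O)c1OC | intermediate
7 | formaldehyde | C=O | starting material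
8 | 3,6-dibromo-2-[4-bromo-3-hydroxy-6-(hydroxymethyl)-2-methoxyphenoxy]-4-(hydroxymethyl)phenol | OCc1cc(Br)c(O)c(Oc2c(CO)cc(Br)c(O)c2OC)c1Br | intermediate
9 | 6-bromo-4-(bromomethyl)-3-[2,5-dibromo-3-(bromomethyl)-6-hydroxyphenoxy]benzene-1,2-diol | BrCc1cc(Br)c(O)c(Oc2c(CBr)cc(Br)c(O)c2O)c1Br | intermediate
10 | 6-bromo-3-[2,5-dibromo-6-hydroxy-3-(hydroxymethyl)phenoxy]-4-(hydroxymethyl)benzene-1,2-diol | OCc1cc(Br)c(O)c(Oc2c(CO)cc(Br)c(O)c2O)c1Br | target

## Step count and risk

Total step count: 6. Longest linear sequence: 6 steps (1 to 10).

Step 5 (key step).
- What may go wrong: condensation of a first-formed hydroxymethyl phenoxide, through its quinone methide, with a still unsubstituted para carbon of another molecule, leading to diarylmethane oligomers. Addition at C1 of ring A may also stall, because that phenoxide is stabilised by two bromines and C1 lies next to C2–Br.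
- Fallback: from 6, two-fold para-formylation under Duff conditions (hexamethylenetetramine, CF3CO2H, 80 °C, then aqueous acid) would give the dialdehyde 2,5-dibromo-3-(4-bromo-6-formyl-3-hydroxy-2-methoxyphenoxy)-4-hydroxybenzaldehyde F1. The formyl groups deactivate the rings and cannot condense further. Reduction with NaBH4 in THF–MeOH at 0 °C returns to the route at 8. The same two C–C bonds are made, but at the aldehyde oxidation level with an iminium electrophile.

Step 2.
- What may go wrong: ether formation through the oxygen between OMe and Br, which is the more acidic hydroxyl and so the more populated mono-anion. A second arylation of the diol, or slow substitution at a fluoride activated only by halogens, is also possible.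
- Fallback: from 1 (used in excess) and 3 under the same base and solvent, the symmetric diol can only give 3-(3,6-dibromo-2-fluorophenoxy)-2-methoxyphenol F2. Amine-mediated ortho-bromination of the phenol (NBS, catalytic iPr2NH, CH2Cl2, 0 °C) then returns to the route at 4. In F2 the position para to the hydroxyl is crowded by the bulky aryloxy group, which supports ortho attack. The fallback trades the choice between two hydroxyls for an ortho/para choice in the bromination.

Step 3.
- What may go wrong: slow addition–elimination, because the fluoride now has an electron-releasing aryloxy neighbour and the substrate is an anion under the conditions. Loss of aryl bromine by base-induced aryne formation or electron-transfer reduction in hot alkoxide is the other risk.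
- Fallback: the order of the two substitutions is inverted. From 3, the potassium alkoxide of 4-methoxybenzyl alcohol in THF–NMP at 25–50 °C should replace one fluoride of the neutral, doubly activated arene to give 1,4-dibromo-2-fluoro-3-[(4-methoxyphenyl)methoxy]benzene F3. Ether formation with 2 (Cs2CO3, NMP, 130 °C), under a carbonate base that is harmless to the C–Br bonds, returns to the route at 5. The fallback replaces steps 2 and 3; its weak point is that the phenoxide substitution then takes place at the less activated fluoride.

Step 6.
- What may go wrong: ionisation of the benzylic bromides to para-hydroxybenzyl cations or quinone methides under the Lewis acid or during hydrolysis, followed by intermolecular alkylation and oligomer formation. Cleavage of the hindered methyl ether may also be incomplete.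
- Fallback: from 8, oxidation of both benzylic alcohols with activated MnO2 in acetone at room temperature would give the dialdehyde 2,5-dibromo-3-(4-bromo-6-formyl-3-hydroxy-2-methoxyphenoxy)-4-hydroxybenzaldehyde F1. Demethylation with BBr3 in CH2Cl2, now on rings that carry no benzylic leaving group, would give 2,5-dibromo-3-(4-bromo-6-formyl-2,3-dihydroxyphenoxy)-4-hydroxybenzaldehyde F4. Reduction with NaBH4 in THF–MeOH at 0 °C returns to the route at 10.

## Further compounds

F1 | step 5 | 2,5-dibromo-3-(4-bromo-6-formyl-3-hydroxy-2-methoxyphenoxy)-4-hydroxybenzaldehyde | O=Cc1cc(Br)c(O)c(Oc2c(C=O)cc(Br)c(O)c2OC)c1Br
F2 | step 2 | 3-(3,6-dibromo-2-fluorophenoxy)-2-methoxyphenol | COc1c(O)cccc1Oc1c(F)c(Br)ccc1Br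
F3 | step 3 | 1,4-dibromo-2-fluoro-3-[(4-methoxyphenyl)methoxy]benzene | COc1ccc(COc2c(F)c(Br)ccc2Br)cc1
F4 | step 6 | 2,5-dibromo-3-(4-bromo-6-formyl-2,3-dihydroxyphenoxy)-4-hydroxybenzaldehyde | O=Cc1cc(Br)c(O)c(Oc2c(C=O)cc(Br)c(O)c2O)c1Br
A1 | alternative 1 | tribromo depsidone (dibenzo[1,4]dioxepinone) with the C3'/C4' cyclic carbonate and the C1 pivaloyloxymethyl group | CC(C)(C)C(=O)OCc1cc(Br)c2OC(=O)c3cc(Br)c4OC(=O)Oc4c3Oc2c1Br
A2 | alternative 1 | [2,5-dibromo-3-(7-bromo-4-hydroxy-2-oxo-1,3-benzodioxole-5-carbonyl)-4-hydroxyphenyl]methyl 2,2-dimethylpropanoate | CC(C)(C)C(=O)OCc1cc(Br)c(O)c(C(=O)c2cc(Br)c3OC(=O)Oc3c2O)c1Br
A3 | alternative 1 | racemic spiro dienone: ring A C3 as the spiro carbon of a benzofuran-3(2H)-one built on ring B, C4 as the dienone carbonyl | CC(C)(C)C(=O)OCC1=C(Br)C2(C(=O)C(Br)=C1)Oc1c3OC(=O)Oc3c(Br)cc1C2=O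
A4 | alternative 2 | 1,1-di(propan-2-yl)-1,3-dihydro-2,1-benzoxasilole with 4-bromo-2,3-dimethoxy-6-(methoxycarbonyl)phenoxy at C3, ethoxy at C4 and trimethylsilyl at C5 (target numbering) | COC(=O)c1cc(Br)c(OC)c(OC)c1Oc1c(OCC)c([Si](C)(C)C)cc2c1[Si](C(C)C)(C(C)C)OC2
A5 | alternative 2 | methyl 5-bromo-3,4-dimethoxy-2-({[di(propan-2-yl)(prop-2-yn-1-yloxy)silyl]ethynyl}oxy)benzoate | COC(=O)c1cc(Br)c(OC)c(OC)c1OC#C[Si](C(C)C)(C(C)C)OCC#C
A6 | alternative 2 | (ethoxyethynyl)trimethylsilane | CCOC#C[Si](C)(C)C
A7 | alternative 3 | methyl 4-[(tert-butyldimethylsilyl)oxy]-2-[2,5-dibromo-6-methoxy-3-(methoxycarbonyl)phenoxy]-3-methoxybenzoate | COC(=O)c1ccc(O[Si](C)(C)C(C)(C)C)c(OC)c1Oc1c(Br)c(C(=O)OC)cc(Br)c1OC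
A8 | alternative 3 | methyl 2,5-dibromo-3-({3-[(tert-butyldimethylsilyl)oxy]-2-methoxycyclohexa-1,3-dien-1-yl}oxy)-4-methoxybenzoate | COC(=O)c1cc(Br)c(OC)c(OC2=C(OC)C(O[Si](C)(C)C(C)(C)C)=CCC2)c1Br
A9 | alternative 3 | methyl prop-2-ynoate (methyl propiolate) | C#CC(=O)OC
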